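(All constants are assumed; what happens was integrated by code.)

Late in a run X is being lost to L while it is still being made from Z, so for one charge read at two times you need to know how fast Z gets through.

    X → L (k1 = 0.0190 s⁻¹)
    Z ⇌ D (K2 = 3.27, k2 = 0.0119 s⁻¹)
    Z → X (k3 = 0.0257 s⁻¹)
    Z + Z ⇌ Z2 (K4 = 49.8 M⁻¹, k4 = 3.67 M⁻¹ s⁻¹)
    Z + X ⇌ Z.X, settled at all times (K5 = 41.6 M⁻¹)

| setting | Friday's | Wednesday's |
|---|---|---|
| Z | 0.050 M | 0.050 M |
| time | 40 s | 20 s |

- which of the two there is more of at the end, counted by the Z in each, Friday's (Z2 / X)
- which of the two there is more of at the end, counted by the Z in each, Wednesday's (Z2 / X)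
- amount of X at the end, in percent of the Z charged, Friday's
- amount of X at the end, in percent of the Z charged, Wednesday's

- percent here means Z units held: one Z2 or Z.X counts as two
- what is said of X includes Z.X
- two of one species on the left: rate k times its square, two consumed each time
- in an amount of X, one Z.X counts as one X
- run time (Friday's): 40 s

Take Wednesday's flask two ways. First, pretend all the Z stands free and leaves by Z → X and Z → D together: that makes 36.1% of the charge into X, before any loss to L. Second, let Z2 take up Z first. The balance of 2 Z with Z2 leaves c(Z) at 0.0179 M, and held there for 20 s it makes 18.4%. The first way gives 1.96 times as much as the second.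

To see which one cheats, divide the rate at which Z goes to X by the rate at which Z goes into Z2. One power of c(Z) cancels and time drops out, leaving a selectivity factor of c_x/c(Z). Here c_x is the rate constant of Z → X over twice that of Z + Z → Z2, 0.00350 M: the crossover level, the free Z at which the two paths take Z equally fast, counting the forward step alone. The charge stands 14.3 times above it, so the first way cheats, and I keep the second.

What was made has stood for half of the run on average, and if I let it all leak to L as free X, that gives me 14.9% of X on Wednesday's and 22.9% on Friday's. Taking what went to X and D out of the Z pool and balancing again leaves Z2 at 43.5% on Wednesday's and 24.1% on Friday's. So I say Z2 in both, on Friday's narrowly.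

The forecast holds that “Z2 acts as a reservoir that feeds free Z”. It gives 24.4% of X for Friday's and 17.8% for Wednesday's, with X ahead on Friday's, where I say Z2, and Z2 ahead on Wednesday's.

The simulation gives Friday's 22.7% of X against 29.3% in Z2, so Z2 leads, and Wednesday's 16.0% against 42.7%, so Z2 leads. At the end of Friday's, free Z is 21% of the charge, 0.0104 M, still above the crossover level, and the path to X takes Z at 0.34 of the rate of the forward path to Z2, up from 0.070 just after the start. In the neighbour flask, Friday's read at 2.5 min, free Z is down to 6.80%, 0.00340 M, level with 0.00350 M, and Z2 holds 3.22%.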